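## Retrosynthetic overview

1. The target is released from its 7,8-cyclic carbonate. Ring B (the pyran) is closed last, by Ph3PAuNTf2-catalysed 6-endo-dig cycloisomerisation of the C1 alcohol onto a non-aromatic chloro-ynenone. This replaces the usual azaphilone logic (aromatic precursor, oxidative dearomatisation, late reductions).
2. The ynenone comes from a Stille coupling of a ring A bromoalkyne with an (E)-vinylstannane that carries the complete side chain.
3. Ring A is made first, by a catalytic asymmetric Diels–Alder reaction of a 1-(Boc-oxy)-2-methyldiene with an acrylimide (sets C8 and C8a, cis). Anti-epoxidation and Boc-relayed epoxide opening then set C7, giving the all-cis C7–O/C8–O/C8a–CH2 triad.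
4. Oxidation-level adjustment of ring A: IBX oxidation/dehydrogenation, conjugate alkynylation, then dichlorination/dehydrochlorination to the 2-chloro-3-alkynyl enone.
5. Side chain: Brown anti-crotylation of methacrolein, hydroboration, cyclodehydration to the trans-oxolane, ozonolysis, chelation-controlled vinyl addition. Ring order: ring A, oxolane (separate branch), ring B.

Assumption: ring positions are cited with the isochromene numbering of the target (C1, O2, C3, C4, C4a, C5–C8, C8a) and oxolane carbons as C2'–C5'; compounds 1, 3, 11, 16, 17 and 22 and all reagents are taken as catalogue items.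

## Route

Step 1
Reactants: 1 (E)-2-methylbut-2-enal (tiglic aldehyde)
Product: 2 tert-butyl (1E)-2-methylbuta-1,3-dien-1-yl carbonate
Conditions: KOt-Bu (1.1 equiv), THF, −78 °C; then Boc2O, −78 → 0 °C
Reagents that add atoms: di-tert-butyl dicarbonate, CC(C)(C)OC(=O)OC(=O)OC(C)(C)C
Why: γ-deprotonation of the s-trans enal gives the (1E)-dienolate, which is O-acylated by Boc2O (dienol carbonate formation).

Step 2
Reactants: 2 tert-butyl (1E)-2-methylbuta-1,3-dien-1-yl carbonate; 3 3-(prop-2-enoyl)-1,3-oxazolidin-2-one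
Product: 4 3-{[(1R,2R)-2-[(tert-butoxycarbonyl)oxy]-3-methylcyclohex-3-en-1-yl]carbonyl}-1,3-oxazolidin-2-one
Conditions: [Cu((R,R)-t-Bu-box)](SbF6)2 (10 mol %), CH2Cl2, −20 °C
Reagents that add atoms: none
Why: Evans bis(oxazoline)–divalent copper catalysed Diels–Alder reaction, in which the 1-oxygen substituent (overriding the 2-methyl group) gives the "ortho" adduct, endo addition to the chelated s-cis acrylimide gives the cis product, and the tert-butyl groups of the square-planar complex shield one dienophile face so that C8a and C8 are set together.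

Step 3
Reactants: 4 Diels–Alder imide
Product: 5 tert-butyl (1R,6S)-6-(hydroxymethyl)-2-methylcyclohex-2-en-1-yl carbonate
Conditions: LiBH4 (1.5 equiv), H2O (1 equiv), Et2O, 0 °C
Reagents that add atoms: none
Why: reductive cleavage of the N-acyloxazolidinone by LiBH4 is much faster than attack on the hindered tert-butyl carbonate and leaves both stereocentres untouched.

Step 4
Reactants: 5 primary alcohol
Product: 6 tert-butyl (1R,6S)-6-{[(tert-butyldiphenylsilyl)oxy]methyl}-2-methylcyclohex-2-en-1-yl carbonate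
Conditions: TBDPSCl, imidazole, DMAP (cat.), CH2Cl2, 0 °C → rt
Reagents that add atoms: tert-butyl(chloro)diphenylsilane, CC(C)(C)[Si](Cl)(c1ccccc1)c1ccccc1
Why: standard silylation of the primary alcohol, which blocks C1–OH from competing in the next step.

Step 5
Reactants: 6 silyl ether
Product: 8 (3aS,4R,7S,7aR)-7-{[(tert-butyldiphenylsilyl)oxy]methyl}-4-hydroxy-3a-methylhexahydro-1,3-benzodioxol-2-one, via anti-epoxide 7 (not isolated)
Conditions: mCPBA, NaHCO3, CH2Cl2, 0 °C; then BF3·OEt2 (0.3 equiv), −40 → 0 °C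
Reagents that add atoms: 3-chloroperbenzoic acid, OOC(=O)c1cccc(Cl)c1
Why: Prilezhaev epoxidation occurs on the face opposite the two cis substituents, and the Boc carbonyl then opens the epoxide at the tertiary carbon with inversion (5-exo neighbouring-group participation, loss of isobutene), so the new C7–O bond is necessarily cis to C8–O and C8a–CH2 while the C6 hydroxyl is trans.

Step 6
Reactants: 8 hydroxy cyclic carbonate
Product: 10 (3aR,7S,7aR)-7-{[(tert-butyldiphenylsilyl)oxy]methyl}-3a-methyl-7,7a-dihydro-1,3-benzodioxole-2,4(3aH)-dione, via ketone 9 (not isolated)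
Conditions: IBX (4 equiv), DMSO/fluorobenzene (1:2), 80 °C
Reagents that add atoms: none
Why: IBX oxidises the secondary alcohol and then dehydrogenates the ketone (Nicolaou IBX dehydrogenation), and because C7 is quaternary the enone can form only towards C5/C4a.

Step 7
Reactants: 10 enone; 11 ethynyl(trimethyl)silane
Product: 12 (3aR,6S,7S,7aR)-7-{[(tert-butyldiphenylsilyl)oxy]methyl}-3a-methyl-6-[(trimethylsilyl)ethynyl]tetrahydro-1,3-benzodioxole-2,4(3aH)-dione
Conditions: 11, n-BuLi, Et2O, −78 °C; Me2AlCl; then Ni(acac)2 (10 mol %), i-Bu2AlH (10 mol %), 10, Et2O, −5 °C; aq. work-up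
Reagents that add atoms: none
Why: Ni(acac)2/i-Bu2AlH-catalysed conjugate addition of the alkynylalane to the s-trans enone (Schwartz conjugate alkynylation) places the alkyne on C4a anti to the neighbouring silyloxymethyl group, a centre that is removed again in step 8.

Step 8
Reactants: 12 β-alkynyl ketone
Product: 14 (3aR,7S,7aR)-7-{[(tert-butyldiphenylsilyl)oxy]methyl}-5-chloro-3a-methyl-6-[(trimethylsilyl)ethynyl]-7,7a-dihydro-1,3-benzodioxole-2,4(3aH)-dione, via dichloro ketone 13 (not isolated)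
Conditions: SO2Cl2 (2.3 equiv), CH2Cl2, 0 °C → rt; evaporate; then DBU (1.5 equiv), CH2Cl2, −20 → 0 °C
Reagents that add atoms: sulfuryl chloride, ClS(Cl)(=O)=O
Why: α,α-dichlorination at the only enolisable position (C5) followed by dehydrochlorination through the propargylic C4a–H installs the C5 chlorine and the C4a=C5 double bond in one operation.

Step 9
Reactants: 14 chloro-enynone (C-silyl)
Product: 15 (3aR,7S,7aR)-6-(bromoethynyl)-7-{[(tert-butyldiphenylsilyl)oxy]methyl}-5-chloro-3a-methyl-7,7a-dihydro-1,3-benzodioxole-2,4(3aH)-dione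
Conditions: NBS (1.1 equiv), AgNO3 (10 mol %), acetone, rt, dark
Reagents that add atoms: N-bromosuccinimide, BrN1C(=O)CCC1=O
Why: AgNO3-catalysed bromodesilylation of the alkynylsilane via a silver acetylide gives the 1-bromoalkyne without base.

Step 10
Reactants: 16 2-methylprop-2-enal (methacrolein); 17 (E)-but-2-ene
Product: 18 (3S,4S)-2,4-dimethylhexa-1,5-dien-3-ol
Conditions: 17, KOt-Bu, n-BuLi, THF, −78 → −45 °C; (−)-Ipc2BOMe, −78 °C; BF3·OEt2; 16, −78 °C; then NaOH, H2O2
Reagents that add atoms: none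
Why: Brown crotylboration, in which the (E)-crotylborane reacts through a chair Zimmerman–Traxler transition state to give the anti product and the (−)-Ipc groups select the aldehyde face, setting the future C2' and C3'.

Step 11
Reactants: 18 dienol
Product: 19 (3S,4S)-3,5-dimethylhex-5-ene-1,4-diol
Conditions: Sia2BH (2.2 equiv, from BH3·THF and 2-methylbut-2-ene), THF, 0 °C; then NaOH, H2O2
Reagents that add atoms: hydrogen peroxide, OO
Why: anti-Markovnikov hydroboration–oxidation, in which the bulky dialkylborane reacts with the monosubstituted vinyl group much faster than with the 1,1-disubstituted alkene.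

Step 12
Reactants: 19 diol
Product: 20 (2S,3S)-3-methyl-2-(prop-1-en-2-yl)oxolane
Conditions: PPh3, DIAD, THF, 0 °C → rt
Reagents that add atoms: none
Why: Mitsunobu cyclodehydration, in which the primary alcohol is activated and displaced by the secondary hydroxyl (5-exo-tet), so both stereocentres are retained and the ring is 2,3-trans.

Step 13
Reactants: 20 isopropenyl oxolane
Product: 21 1-[(2S,3S)-3-methyloxolan-2-yl]ethan-1-one
Conditions: O3, CH2Cl2, −78 °C; then Me2S
Reagents that add atoms: ozone, [O-][O+]=O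
Why: ozonolysis of the 1,1-disubstituted alkene gives the methyl ketone, whose trans arrangement is also the thermodynamically preferred one.

Step 14
Reactants: 21 methyl ketone; 22 (E)-1,2-bis(tributylstannyl)ethene
Product: 23 (2S,3E)-2-[(2S,3S)-3-methyloxolan-2-yl]-4-(tributylstannyl)but-3-en-2-ol
Conditions: 22, n-BuLi, THF, −78 °C; MgBr2·OEt2; then 21, −78 °C; aq. NH4Cl
Reagents that add atoms: none
Why: tin–lithium exchange, transmetalation and Cram-chelate-controlled Grignard addition, in which magnesium bridges the ketone and ring oxygens and the vinyl group attacks anti to C3', giving the (S)-carbinol.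

Step 15
Reactants: 15 bromoalkyne; 23 vinylstannane
Product: 24 (3aR,7S,7aR)-7-{[(tert-butyldiphenylsilyl)oxy]methyl}-5-chloro-6-{(3E,5S)-5-hydroxy-5-[(2S,3S)-3-methyloxolan-2-yl]hex-3-en-1-yn-1-yl}-3a-methyl-7,7a-dihydro-1,3-benzodioxole-2,4(3aH)-dione
Conditions: Pd2(dba)3 (5 mol %), AsPh3 (20 mol %), THF, rt
Reagents that add atoms: none
Why: Stille coupling of the 1-bromoalkyne with the vinylstannane through zerovalent palladium proceeds under neutral conditions with retention of the E geometry and tolerates the free tertiary alcohol.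

Step 16
Reactants: 24 silyl-protected ynenone
Product: 25 (3aR,7S,7aR)-5-chloro-6-{(3E,5S)-5-hydroxy-5-[(2S,3S)-3-methyloxolan-2-yl]hex-3-en-1-yn-1-yl}-7-(hydroxymethyl)-3a-methyl-7,7a-dihydro-1,3-benzodioxole-2,4(3aH)-dione
Conditions: HF·pyridine, pyridine, THF, 0 °C → rt
Reagents that add atoms: none
Why: buffered fluoride cleaves the silyl ether without touching the cyclic carbonate, the ynenone or the tertiary allylic alcohol.

Step 17
Reactants: 25 hydroxy ynenone
Product: 26 (7R,8R,8aS)-5-chloro-3-{(1E,3S)-3-hydroxy-3-[(2S,3S)-3-methyloxolan-2-yl]but-1-en-1-yl}-7-methyl-6-oxo-1,7,8,8a-tetrahydro-6H-isochromene-7,8-diyl carbonate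
Conditions: Ph3PAuNTf2 (5 mol %), CH2Cl2, 0 °C → rt
Reagents that add atoms: none
Why: π-acid-catalysed 6-endo-dig hydroalkoxylation (cycloisomerisation) by monovalent gold, in which C3 is the δ-position of the ynenone and carries the donor vinyl group, so the C1 hydroxyl attacks C3 rather than C4 and ring B forms with no change at any stereocentre.

Step 18
Reactants: 26 cyclic carbonate
Product: 27 (7R,8R,8aS)-5-chloro-7,8-dihydroxy-3-{(1E,3S)-3-hydroxy-3-[(2S,3S)-3-methyloxolan-2-yl]but-1-en-1-yl}-7-methyl-1,7,8,8a-tetrahydro-6H-isochromen-6-one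
Conditions: K2CO3 (0.2 equiv), MeOH, 0 °C
Reagents that add atoms: none
Why: methanolysis (transesterification) of the strained five-membered cyclic carbonate releases the cis-7,8-diol under conditions too mild to affect the dienone or the stereocentres.

## Compound list

1 | (E)-2-methylbut-2-enal (tiglic aldehyde) | C/C=C(\C)C=O | starting material
2 | tert-butyl (1E)-2-methylbuta-1,3-dien-1-yl carbonate | CC(C)(C)OC(=O)O/C=C(C)/C=C | intermediate
3 | 3-(prop-2-enoyl)-1,3-oxazolidin-2-one | C=CC(=O)N1CCOC1=O | starting material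
4 | 3-{[(1R,2R)-2-[(tert-butoxycarbonyl)oxy]-3-methylcyclohex-3-en-1-yl]carbonyl}-1,3-oxazolidin-2-one | C1CC=C(C)[C@H](OC(=O)OC(C)(C)C)[C@@H]1C(=O)N2CCOC2=O | intermediate
5 | tert-butyl (1R,6S)-6-(hydroxymethyl)-2-methylcyclohex-2-en-1-yl carbonate | C1CC=C(C)[C@H](OC(=O)OC(C)(C)C)[C@@H]1CO | intermediate
6 | tert-butyl (1R,6S)-6-{[(tert-butyldiphenylsilyl)oxy]methyl}-2-methylcyclohex-2-en-1-yl carbonate | C1CC=C(C)[C@H](OC(=O)OC(C)(C)C)[C@@H]1CO[Si](c2ccccc2)(c3ccccc3)C(C)(C)C | intermediate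
7 | tert-butyl (1R,2R,3S,6R)-3-{[(tert-butyldiphenylsilyl)oxy]methyl}-1-methyl-7-oxabicyclo[4.1.0]heptan-2-yl carbonate (oxirane trans to both ring substituents) | C1C[C@H]2O[C@@]2(C)[C@H](OC(=O)OC(C)(C)C)[C@@H]1CO[Si](c3ccccc3)(c4ccccc4)C(C)(C)C | intermediate (not isolated)
8 | (3aS,4R,7S,7aR)-7-{[(tert-butyldiphenylsilyl)oxy]methyl}-4-hydroxy-3a-methylhexahydro-1,3-benzodioxol-2-one | C1C[C@@H](O)[C@]2(C)OC(=O)O[C@@H]2[C@@H]1CO[Si](c3ccccc3)(c4ccccc4)C(C)(C)C | intermediate
9 | (3aR,7S,7aR)-7-{[(tert-butyldiphenylsilyl)oxy]methyl}-3a-methyltetrahydro-1,3-benzodioxole-2,4(3aH)-dione | C1CC(=O)[C@]2(C)OC(=O)O[C@@H]2[C@@H]1CO[Si](c3ccccc3)(c4ccccc4)C(C)(C)C | intermediate (not isolated)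
10 | (3aR,7S,7aR)-7-{[(tert-butyldiphenylsilyl)oxy]methyl}-3a-methyl-7,7a-dihydro-1,3-benzodioxole-2,4(3aH)-dione | C1=CC(=O)[C@]2(C)OC(=O)O[C@@H]2[C@@H]1CO[Si](c3ccccc3)(c4ccccc4)C(C)(C)C | intermediate
11 | ethynyl(trimethyl)silane | C#C[Si](C)(C)C | starting material
12 | (3aR,6S,7S,7aR)-7-{[(tert-butyldiphenylsilyl)oxy]methyl}-3a-methyl-6-[(trimethylsilyl)ethynyl]tetrahydro-1,3-benzodioxole-2,4(3aH)-dione | C1C(=O)[C@]2(C)OC(=O)O[C@@H]2[C@H](CO[Si](c3ccccc3)(c4ccccc4)C(C)(C)C)[C@H]1C#C[Si](C)(C)C | intermediate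
13 | (3aR,6S,7S,7aR)-7-{[(tert-butyldiphenylsilyl)oxy]methyl}-5,5-dichloro-3a-methyl-6-[(trimethylsilyl)ethynyl]tetrahydro-1,3-benzodioxole-2,4(3aH)-dione | C1(Cl)(Cl)C(=O)[C@]2(C)OC(=O)O[C@@H]2[C@H](CO[Si](c3ccccc3)(c4ccccc4)C(C)(C)C)[C@H]1C#C[Si](C)(C)C | intermediate (not isolated)
14 | (3aR,7S,7aR)-7-{[(tert-butyldiphenylsilyl)oxy]methyl}-5-chloro-3a-methyl-6-[(trimethylsilyl)ethynyl]-7,7a-dihydro-1,3-benzodioxole-2,4(3aH)-dione | C1(C#C[Si](C)(C)C)=C(Cl)C(=O)[C@]2(C)OC(=O)O[C@@H]2[C@@H]1CO[Si](c3ccccc3)(c4ccccc4)C(C)(C)C | intermediate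
15 | (3aR,7S,7aR)-6-(bromoethynyl)-7-{[(tert-butyldiphenylsilyl)oxy]methyl}-5-chloro-3a-methyl-7,7a-dihydro-1,3-benzodioxole-2,4(3aH)-dione | C1(C#CBr)=C(Cl)C(=O)[C@]2(C)OC(=O)O[C@@H]2[C@@H]1CO[Si](c3ccccc3)(c4ccccc4)C(C)(C)C | intermediate
16 | 2-methylprop-2-enal (methacrolein) | CC(=C)C=O | starting material
17 | (E)-but-2-ene | C/C=C/C | starting material
18 | (3S,4S)-2,4-dimethylhexa-1,5-dien-3-ol | C=C[C@H](C)[C@H](O)C(C)=C | intermediate
19 | (3S,4S)-3,5-dimethylhex-5-ene-1,4-diol | OCC[C@H](C)[C@H](O)C(C)=C | intermediate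
20 | (2S,3S)-3-methyl-2-(prop-1-en-2-yl)oxolane | C[C@H]1CCO[C@@H]1C(C)=C | intermediate
21 | 1-[(2S,3S)-3-methyloxolan-2-yl]ethan-1-one | C[C@H]1CCO[C@@H]1C(C)=O | intermediate
22 | (E)-1,2-bis(tributylstannyl)ethene | CCCC[Sn](CCCC)(CCCC)/C=C/[Sn](CCCC)(CCCC)CCCC | starting material
23 | (2S,3E)-2-[(2S,3S)-3-methyloxolan-2-yl]-4-(tributylstannyl)but-3-en-2-ol | C[C@H]1CCO[C@@H]1[C@@](C)(O)/C=C/[Sn](CCCC)(CCCC)CCCC | intermediate
24 | (3aR,7S,7aR)-7-{[(tert-butyldiphenylsilyl)oxy]methyl}-5-chloro-6-{(3E,5S)-5-hydroxy-5-[(2S,3S)-3-methyloxolan-2-yl]hex-3-en-1-yn-1-yl}-3a-methyl-7,7a-dihydro-1,3-benzodioxole-2,4(3aH)-dione | C[C@H]1CCO[C@@H]1[C@@](C)(O)/C=C/C#CC2=C(Cl)C(=O)[C@]3(C)OC(=O)O[C@@H]3[C@@H]2CO[Si](c4ccccc4)(c5ccccc5)C(C)(C)C | intermediate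
25 | (3aR,7S,7aR)-5-chloro-6-{(3E,5S)-5-hydroxy-5-[(2S,3S)-3-methyloxolan-2-yl]hex-3-en-1-yn-1-yl}-7-(hydroxymethyl)-3a-methyl-7,7a-dihydro-1,3-benzodioxole-2,4(3aH)-dione | C[C@H]1CCO[C@@H]1[C@@](C)(O)/C=C/C#CC2=C(Cl)C(=O)[C@]3(C)OC(=O)O[C@@H]3[C@@H]2CO | intermediate
26 | (7R,8R,8aS)-5-chloro-3-{(1E,3S)-3-hydroxy-3-[(2S,3S)-3-methyloxolan-2-yl]but-1-en-1-yl}-7-methyl-6-oxo-1,7,8,8a-tetrahydro-6H-isochromene-7,8-diyl carbonate (7,8-cyclic carbonate of the target) | C[C@H]1CCO[C@@H]1[C@@](C)(O)/C=C/C1=CC2=C(Cl)C(=O)[C@]3(C)OC(=O)O[C@@H]3[C@@H]2CO1 | intermediate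
27 | (7R,8R,8aS)-5-chloro-7,8-dihydroxy-3-{(1E,3S)-3-hydroxy-3-[(2S,3S)-3-methyloxolan-2-yl]but-1-en-1-yl}-7-methyl-1,7,8,8a-tetrahydro-6H-isochromen-6-one | C[C@H]1CCO[C@@H]1[C@@](C)(O)/C=C/C1=CC2=C(Cl)C(=O)[C@](C)(O)[C@H](O)[C@@H]2CO1 | target

## Step count and risk

Total step count: 18. Longest linear sequence: 13 steps (steps 1–9, then 15–18); the side-chain branch is steps 10–14.

The three steps most likely to fail:

Step 2 (asymmetric Diels–Alder). The 2-methyl group opposes the regiochemical preference of the Boc-oxy group, and this diene has not been used with the [Cu(t-Bu-box)](SbF6)2 catalyst. If regio-, endo- or enantioselectivity is poor, the activation mode is changed from Lewis-acid chelation to iminium catalysis. The fallback sets out from diene 2, which is combined with acrolein and (2S,5S)-5-benzyl-2,2,3-trimethylimidazolidin-4-one hydrochloride (20 mol %, MeCN/H2O, −10 °C) to give the cis aldehyde tert-butyl (1R,6R)-6-formyl-2-methylcyclohex-2-en-1-yl carbonate F1. Reduction of F1 with NaBH4 in MeOH at 0 °C comes back to the route at alcohol 5.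

Step 8 (dichlorination/dehydrochlorination). Over-chlorination, or base-induced vinylogous loss of the C8 carbonate, could destroy 12 or 14. The fallback replaces the alkynyl-ketone approach by cross-coupling on a chloro enol triflate and sets out from enone 10, so it also bypasses step 7. Wacker–Tsuji oxidation (Na2PdCl4 cat., t-BuOOH, AcOH/H2O, 50 °C) gives the cyclic 1,3-dione, written as its enol (3aR,7S,7aR)-7-{[(tert-butyldiphenylsilyl)oxy]methyl}-6-hydroxy-3a-methyl-7,7a-dihydro-1,3-benzodioxole-2,4(3aH)-dione F2. NCS in CH2Cl2 chlorinates the central carbon to give (3aR,7S,7aR)-7-{[(tert-butyldiphenylsilyl)oxy]methyl}-5-chloro-6-hydroxy-3a-methyl-7,7a-dihydro-1,3-benzodioxole-2,4(3aH)-dione F3. Tf2O/pyridine at −78 °C sulfonylates the less hindered enol oxygen (remote from the quaternary carbon) to give (3aR,7S,7aR)-7-{[(tert-butyldiphenylsilyl)oxy]methyl}-5-chloro-3a-methyl-2,4-dioxo-3a,4,7,7a-tetrahydro-1,3-benzodioxol-6-yl trifluoromethanesulfonate F4. Sonogashira coupling of F4 with 11 (Pd(PPh3)4, CuI, Et3N, THF) comes back to the route at 14.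

Step 17 (6-endo-dig cycloisomerisation). Competing 5-exo closure at C4, or Ph3PAuNTf2-induced decomposition of the dienyne, is possible. The fallback closes ring B by addition–elimination instead of π-acid catalysis and sets out from 25. Pyrrolidine (1.05 equiv, THF, 0 °C) adds to C3 in a 1,6-aza-Michael reaction to give the vinylogous amide (3aR,7S,7aR)-5-chloro-6-{(1E,3E,5S)-5-hydroxy-5-[(2S,3S)-3-methyloxolan-2-yl]-2-(pyrrolidin-1-yl)hexa-1,3-dien-1-yl}-7-(hydroxymethyl)-3a-methyl-7,7a-dihydro-1,3-benzodioxole-2,4(3aH)-dione F5. Warming F5 with PPTS in wet MeCN lets the C1 hydroxyl displace pyrrolidine at C3, which comes back to the route at 26.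

## Further compounds

F1 | step 2 | tert-butyl (1R,6R)-6-formyl-2-methylcyclohex-2-en-1-yl carbonate | C1CC=C(C)[C@H](OC(=O)OC(C)(C)C)[C@@H]1C=O
F2 | step 8 | (3aR,7S,7aR)-7-{[(tert-butyldiphenylsilyl)oxy]methyl}-6-hydroxy-3a-methyl-7,7a-dihydro-1,3-benzodioxole-2,4(3aH)-dione | OC1=CC(=O)[C@]2(C)OC(=O)O[C@@H]2[C@@H]1CO[Si](c3ccccc3)(c4ccccc4)C(C)(C)C
F3 | step 8 | (3aR,7S,7aR)-7-{[(tert-butyldiphenylsilyl)oxy]methyl}-5-chloro-6-hydroxy-3a-methyl-7,7a-dihydro-1,3-benzodioxole-2,4(3aH)-dione | OC1=C(Cl)C(=O)[C@]2(C)OC(=O)O[C@@H]2[C@@H]1CO[Si](c3ccccc3)(c4ccccc4)C(C)(C)C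
F4 | step 8 | (3aR,7S,7aR)-7-{[(tert-butyldiphenylsilyl)oxy]methyl}-5-chloro-3a-methyl-2,4-dioxo-3a,4,7,7a-tetrahydro-1,3-benzodioxol-6-yl trifluoromethanesulfonate | FC(F)(F)S(=O)(=O)OC1=C(Cl)C(=O)[C@]2(C)OC(=O)O[C@@H]2[C@@H]1CO[Si](c3ccccc3)(c4ccccc4)C(C)(C)C
F5 | step 17 | (3aR,7S,7aR)-5-chloro-6-{(1E,3E,5S)-5-hydroxy-5-[(2S,3S)-3-methyloxolan-2-yl]-2-(pyrrolidin-1-yl)hexa-1,3-dien-1-yl}-7-(hydroxymethyl)-3a-methyl-7,7a-dihydro-1,3-benzodioxole-2,4(3aH)-dione | C[C@H]1CCO[C@@H]1[C@@](C)(O)/C=C/C(N4CCCC4)=C\C2=C(Cl)C(=O)[C@]3(C)OC(=O)O[C@@H]3[C@@H]2CO
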